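4 questions are asked of these flasks, and I carry one quantity towards them.

the same everywhere: catalyst 0.0400 M

| charge | substrate | coupling partner | time |
|---|---|---|---|
| Sunday's | 0.500 M | 0.600 M |  |
| Friday's | 1.00 M | 0.600 M |  |
| Monday's | 0.500 M | 0.300 M |  |
| Wednesday's | 0.500 M | 0.600 M | 22 min |

| run | time / min | [target] / M |
|---|---|---|
| Sunday's run | 0.30 | 0.093 |
| Sunday's run | 0.56 | 0.155 |
| Sunday's run | 1.1 | 0.235 |
| Sunday's run | 2.0 | 0.312 |
| Sunday's run | 3.9 | 0.388 |
| Sunday's run | 7.4 | 0.446 |
| Friday's run | 0.30 | 0.116 |
| Friday's run | 0.56 | 0.186 |
| Friday's run | 1.1 | 0.291 |
| Friday's run | 2.0 | 0.395 |
| Friday's run | 3.9 | 0.489 |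
| Friday's run | 7.4 | 0.560 |
| Monday's run | 0.30 | 0.055 |
| Monday's run | 0.56 | 0.087 |
| Monday's run | 1.1 | 0.128 |
| Monday's run | 2.0 | 0.192 |
| Monday's run | 3.9 | 0.238 |
| Monday's run | 7.4 | 0.279 |

(standard deviation of a reading: 0.004 M)

- the exponent of [coupling partner] in the starting rate at the charge of the Sunday's run (at the point where two percent of the substrate have become target)
- the exponent of [substrate] in the starting rate at the charge of the Sunday's run (at the point where two percent of the substrate have become target) (one fixed amount of target, the same in the runs compared)
- target in the Wednesday's run at 22 min, as a share of the substrate charged
- which of these the readings show (the product reacts on with the second partner / the two partners rest in a complex / the catalyst dies in pairs / an uncatalysed path runs beside / nothing beyond the main steps / the by-product ties up the catalyst)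

- Overall: substrate + coupling partner -> target, with catalyst as catalyst.
- Constant volume, constant temperature.
- What is held in complexes is read along with the free species.
- "The second partner" is coupling partner.
- An order is taken over about fifteen percent of the charge, up and down.

1. I write x for the share of the substrate charge that has become target, and q for the coupling partner charge over the substrate charge. Sunday has q = 1.20, above the crossing at 1, so substrate is the limiting reagent. Monday has q = 0.600 and Friday q = 0.600, so the partner limits those two flasks.

2. My bench rule is the plain second-order law. The pace of x is a constant times the substrate share left, times the partner left, counted in the same shares of the substrate charge. Integrated through Sunday's last reading, it gives 0.585 min⁻¹. I call this the share clock, the pace of x per substrate share left per partner share left.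

3. Taken strictly, the rule makes this clock follow the substrate charge. Friday holds twice Sunday's substrate, so the rule asks for 1.17 min⁻¹ on Friday.

4. Friday's last reading gives 0.638 min⁻¹, which is less. The ratio of Friday's clock to Sunday's is 1.09. The rule stops here: the clock does not follow the charge. I therefore keep the clock in shares.

5. Wednesday has Sunday's charge, so I run Sunday's clock to 22 min. That gives me 98.6 %.

6. The forecast gives a partner order of 0.98, a substrate order of 0.33, 98.3 % of the substrate charge as target on Wednesday, and "the by-product ties up the catalyst". Its ground is this: “Something built up alongside the target therefore occupies the catalyst about as strongly as substrate”. My number for Wednesday stands above the forecast's.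

7. The flask gives a partner order of 1.0, a substrate order of 0.27, 98.2 % of the substrate charge as target on Wednesday, and "the by-product ties up the catalyst".

    catalyst + substrate ⇌ catalyst-substrate complex, settled at all times (7.170 M⁻¹)
    catalyst-substrate complex + coupling partner → target + catalyst + by-product (21.96 M⁻¹ min⁻¹)
    catalyst + by-product ⇌ catalyst-by-product complex, settled at all times (10.50 M⁻¹)

The forecast's substrate order is higher than the flask's. The fit with nothing beyond the main steps forecasts 99.7 % for Wednesday. Put through the same law, Wednesday's 98.2 % means a mean clock of 0.528 min⁻¹ over 22 min, slower than Sunday's. Sunday's clock, set on Monday's q, brings Monday's target to half of its substrate charge at 4.69 min. Monday's flask comes to that point at 4.52 min.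

Readings and results stem from a simulated flask for substances that don't exist; the scatter is artificial.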